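**Retrosynthetic overview**
1. Target ⇐ 20,12-lactone diacid 15 (lactone → lactol/aldehyde); both axial carbinols (3β, 12α) come from hydride reductions, and lactonisation singles out C20.
2. Ring D last: C13–C16 bond by gold-catalysed Conia-ene cyclisation of a C12 silyl enol ether onto the 8-propargyl group.
3. Ring A: Robinson annulation with Nazarov's reagent on the ring B β-keto ester (C10–C1, C4–C5), then reductive trans A/B junction (C5) and C4 methylation.
4. Rings B/C with C8 and C9: organocatalytic desymmetrising intramolecular Michael addition (C9–C10) of achiral dienone 4.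
5. Dienone 4 ⇐ 4-propargylphenol + dimethyl 3-oxoglutarate by a new oxidative dearomative C6–C8 coupling. Ring order: C (arene) → B → A → D.

Assumption: the target is handled as the open 12-hydroxy-20-aldehyde as drawn (it can equilibrate with lactol ring tautomers, which are the same compound); 1 and 6 are taken as purchasable building blocks.

Numbering: gibberellane numbering is used for all intermediates (ring A C1–C5, C10; ring B C5, C6, C8, C9, C10; ring C C8, C9, C11–C14; ring D C8, C13–C16; C17 methylene; C18 methyl and C19 carboxyl on C4; C7 carboxyl on C6; C20 on C10). α is the face of C20, β the opposite face.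

**Step 1**
Reactants: 1 4-(prop-2-yn-1-yl)phenol; 2 dimethyl 3-oxopentanedioate
Product: 4 dimethyl 2-[4-oxo-1-(prop-2-yn-1-yl)cyclohexa-2,5-dien-1-yl]-3-oxopentanedioate, via TMS enol ether 3 (not isolated)
Conditions: 2 (3 equiv), N,O-bis(trimethylsilyl)acetamide, CH2Cl2, rt; then added to 1, PhI(OAc)2 (1.1 equiv), (CF3)2CHOH/CH2Cl2 4:1, −20 °C, 10 min; cold pH 7 buffer
Reagents that add atoms: none
Why: Proposed new method: an intermolecular oxidative dearomative Mukaiyama-type para-alkylation, in which ligand exchange of the phenol at trivalent iodine and ionisation in (CF3)2CHOH give a solvent-stabilised 4-propargylphenoxenium ion that the π-nucleophilic silyl enol ether 3 attacks at the substituted para carbon, and loss of the silyl group then leaves the C6–C8 bond and the quaternary C8 of an achiral dienone (C6 is a stereolabile keto–enol carbon, so no stereocentre is fixed); the closest known reaction type is the PhI(OAc)2/(CF3)2CHOH oxidative Hosomi–Sakurai para-allylation of 4-alkylphenols with allylsilanes.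

**Step 2**
Reactants: 4 dienone keto diester
Product: 5 dimethyl 2,5-dioxo-7a-(prop-2-yn-1-yl)-2,3,3a,4,5,7a-hexahydro-1H-indene-1,3-dicarboxylate (cis-fused; 8β-propargyl, 9β-H; C6 and C10 are epimerisable β-keto ester carbons)
Conditions: 3,5-bis(trifluoromethyl)phenyl squaramide of 9-amino(9-deoxy)epi-quinine or of 9-amino(9-deoxy)epi-quinidine (10 mol%), toluene, −20 °C (the cinchona series that gives the configuration shown is used; its pseudo-enantiomer gives ent-5)
Reagents that add atoms: none
Why: Organocatalytic desymmetrising intramolecular Michael addition: the catalyst amine deprotonates the C10 methylene while the squaramide binds the dienone carbonyl, so 5-exo-trig attack occurs on one enantiotopic enone arm only, which fixes the quaternary C8 and, through the cis ring fusion enforced by the tether, C9 (9-H cis to the 8-propargyl group), while the labile C6 epimers of 4 converge under the amine.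

**Step 3**
Reactants: 5 bicyclic β-keto ester; 6 methyl 5-methoxy-3-oxopentanoate
Product: 9 rings A/B/C tricycle: 3-oxo-Δ4(5) alkylidene β-keto ester (C19 methyl ester on C4) with 12-oxo-Δ13(14) enone and 8β-propargyl and 9β-H and 10α-CO2Me (C20) and 6β-CO2Me (C7), via Nazarov reagent 7 (not isolated), via Michael adduct 8 (not isolated)
Conditions: 6 (1.5 equiv), DBU (0.2 equiv), MeCN, 0 °C → rt; then pyrrolidine/AcOH (0.3 equiv each), toluene, 4 Å sieves, 80 °C
Reagents that add atoms: none
Why: Robinson annulation with Nazarov's reagent: base-induced loss of MeOH from 6 gives vinyl ketone 7, the C10 enolate of 5 adds to it from the convex β-face of the cis-fused bicycle (anti to ring C) so that C1 is β and the C20 ester α, and intramolecular Knoevenagel (aldol) condensation of the new C4 methylene with the C5 ketone closes ring A, the vinylogously acidic C6–H settling as the convex-face 6β-ester.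

**Step 4**
Reactants: 9 tricyclic alkylidene β-keto ester
Product: 10 trans-A/B β-keto ester (5β-H; C4 enolisable; otherwise as 9)
Conditions: SmI2 (2.2 equiv), THF/MeOH, −78 °C
Reagents that add atoms: none
Why: Chemoselective single-electron conjugate reduction: the doubly activated C4=C5 alkene is reduced far more readily than the ring C enone or the alkyne, and protonation of the C5 carbanion axially on ring A and anti to the axial C20 ester (the course of dissolving-metal enone reductions) is expected to give the trans A/B junction.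

**Step 5**
Reactants: 10 trans-fused β-keto ester
Product: 11 4β-methyl-4α-methoxycarbonyl 3-ketone (C4 quaternary; 6β-ester; ring C enone and propargyl unchanged)
Conditions: NaOMe (1.2 equiv), MeOH, rt, 2 h; then MeI, 0 °C → rt
Reagents that add atoms: iodomethane, CI
Why: β-Keto ester alkylation: the slight excess of methoxide first equilibrates C6 to the more stable 6β-ester (trans to C4), then MeI attacks the C4 enolate from the β-face opposite the 1,3-diaxial C20 ester, giving 4β-methyl/4α-ester as is usual for 2-alkoxycarbonyl ketone enolates next to an angular substituent.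

**Step 6**
Reactants: 11 3,12-dioxo enone triester
Product: 12 3β-hydroxy 12-(tert-butyldimethylsilyloxy)-Δ12(13) silyl enol ether triester
Conditions: KBH(sec-Bu)3 (2.3 equiv), THF, −78 °C; then TBSCl (1.3 equiv), HMPA, −78 → 0 °C; H2O work-up
Reagents that add atoms: tert-butyldimethylsilyl chloride, CC(C)(C)[Si](C)(C)Cl
Why: Bulky borohydride reductions: equatorial attack on the C3 ketone gives the axial 3β-alcohol, and 1,4-reduction of the β-unsubstituted ring C enone gives the regiodefined C12(O)=C13 potassium enolate, which is O-silylated while the hindered neopentylic C3 alkoxide is not.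

**Step 7**
Reactants: 12 silyl enol ether alkyne
Product: 13 tetracyclic 12-ketone with C16=C17 exocyclic methylene (3β-OH; C7, C19, C20 methyl esters)
Conditions: [(2-biphenyl)(t-Bu)2P]Au(NCMe)SbF6 (5 mol%), CH2Cl2/MeOH 10:1, rt
Reagents that add atoms: none
Why: Gold-catalysed Conia-ene-type 5-exo-dig carbocyclisation: the alkyne activated by cationic monovalent gold is attacked by C13 of the silyl enol ether, and protodeauration/desilylation by MeOH gives the bicyclo[3.2.1]octanone, the C13 configuration being dictated by bridging from the 8β-propargyl group.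

**Step 8**
Reactants: 13 tetracyclic 12-ketone triester
Product: 14 20,12α-lactone (δ-lactone C20(=O)–O–C12) with 3β-OH and C7, C19 methyl esters
Conditions: KBH(sec-Bu)3 (1.5 equiv), THF, −78 → −20 °C; H2O work-up
Reagents that add atoms: none
Why: Diastereoselective ketone reduction then lactonisation: the α-face of C12 is blocked by the axial C10 substituent, so hydride enters from the β (equatorial) side to give the axial 12α-alkoxide, which is 1,3-diaxial to C10 and acylates at once on the C20 ester, differentiating C20 from C7 and C19.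

**Step 9**
Reactants: 14 lactone dimethyl ester
Product: 15 20,12α-lactone 7,19-dicarboxylic acid (3β-OH)
Conditions: NaSPr (8 equiv), HMPA, rt; then aq. HCl
Reagents that add atoms: none
Why: SN2 O-demethylation of the two hindered methyl esters by thiolate, which is non-hydrolytic and so avoids retro-aldol at C3 and epimerisation at C6, while the lactone is attacked only reversibly.

**Step 10**
Reactants: 15 lactone diacid
Product: 17 target CNP0218328.1 (3β,12α-dihydroxy-20-oxo-gibberell-16-ene-7,19-dioic acid), via 20,12-lactol 16 (not isolated)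
Conditions: i-Bu2AlH (5 equiv), THF/CH2Cl2, −78 °C; aq. HCl (pH 3) work-up
Reagents that add atoms: none
Why: Partial reduction of a lactone to the lactol at −78 °C, the carboxylic acids being masked in situ as unreactive aluminium carboxylates; the lactol is the ring tautomer of the 12-hydroxy-20-aldehyde, which is the target.

**Compound list**
1 | 4-(prop-2-yn-1-yl)phenol | C#CCc1ccc(O)cc1 | starting material
2 | dimethyl 3-oxopentanedioate | COC(=O)CC(=O)CC(=O)OC | starting material
3 | dimethyl 3-[(trimethylsilyl)oxy]pent-2-enedioate (TMS enol ether of 2) | COC(=O)C=C(CC(=O)OC)O[Si](C)(C)C | intermediate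
4 | dimethyl 2-[4-oxo-1-(prop-2-yn-1-yl)cyclohexa-2,5-dien-1-yl]-3-oxopentanedioate (achiral dienone; C6 stereolabile) | COC(=O)CC(=O)C(C(=O)OC)C1(CC#C)C=CC(=O)C=C1 | intermediate
5 | dimethyl 2,5-dioxo-7a-(prop-2-yn-1-yl)-2,3,3a,4,5,7a-hexahydro-1H-indene-1,3-dicarboxylate, cis-fused, 8β-propargyl, 9β-H (C6, C10 epimerisable, not assigned) | C#CC[C@]23C=CC(=O)C[C@H]2C(C(=O)OC)C(=O)C3C(=O)OC | intermediate
6 | methyl 5-methoxy-3-oxopentanoate | COCCC(=O)CC(=O)OC | starting material
7 | methyl 3-oxopent-4-enoate (Nazarov reagent) | C=CC(=O)CC(=O)OC | intermediate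
8 | Michael adduct: 5 bearing a 5-methoxy-3,5-dioxopentyl chain on C10 (C1 β, C20 ester α; C6 not assigned) | C#CC[C@]23C=CC(=O)C[C@H]2[C@](C(=O)OC)(CCC(=O)CC(=O)OC)C(=O)C3C(=O)OC | intermediate
9 | rings A/B/C tricycle: 3-oxo-Δ4(5) alkylidene β-keto ester, 12-oxo-Δ13(14) enone, 8β-propargyl, 9β-H, 10α-CO2Me, 6β-CO2Me | C#CC[C@]23C=CC(=O)C[C@H]2[C@]1(C(=O)OC)CCC(=O)C(C(=O)OC)=C1[C@@H]3C(=O)OC | intermediate
10 | as 9 but C4–C5 saturated, 5β-H, trans A/B (C4 enolisable, not assigned) | C#CC[C@]23C=CC(=O)C[C@H]2[C@]1(C(=O)OC)CCC(=O)C(C(=O)OC)[C@H]1[C@@H]3C(=O)OC | intermediate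
11 | as 10 with quaternary C4: 4β-methyl, 4α-CO2Me | C#CC[C@]23C=CC(=O)C[C@H]2[C@]1(C(=O)OC)CCC(=O)[C@@](C)(C(=O)OC)[C@H]1[C@@H]3C(=O)OC | intermediate
12 | 3β-hydroxy 12-(tert-butyldimethylsilyloxy)-Δ12(13) enol ether, 8β-propargyl, triester | C#CC[C@]23CC=C(O[Si](C)(C)C(C)(C)C)C[C@H]2[C@]1(C(=O)OC)CC[C@H](O)[C@@](C)(C(=O)OC)[C@H]1[C@@H]3C(=O)OC | intermediate
13 | trimethyl 3β-hydroxy-12-oxogibberell-16-ene-7,19,20-trioate | C=C1C[C@]23C[C@H]1C(=O)C[C@H]2[C@]1(C(=O)OC)CC[C@H](O)[C@@](C)(C(=O)OC)[C@H]1[C@@H]3C(=O)OC | intermediate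
14 | dimethyl 3β-hydroxy-gibberell-16-ene-7,19-dioate 20,12α-lactone | C=C1C[C@]23C[C@H]1[C@@H]4C[C@H]2[C@]1(C(=O)O4)CC[C@H](O)[C@@](C)(C(=O)OC)[C@H]1[C@@H]3C(=O)OC | intermediate
15 | 3β-hydroxy-gibberell-16-ene-7,19-dioic acid 20,12α-lactone | C=C1C[C@]23C[C@H]1[C@@H]4C[C@H]2[C@]1(C(=O)O4)CC[C@H](O)[C@@](C)(C(=O)O)[C@H]1[C@@H]3C(=O)O | intermediate
16 | 20,12α-lactol of the target (C20 hemiacetal carbon not assigned) | C=C1C[C@]23C[C@H]1[C@@H]4C[C@H]2[C@]1(C(O)O4)CC[C@H](O)[C@@](C)(C(=O)O)[C@H]1[C@@H]3C(=O)O | intermediate
17 | CNP0218328.1, 3β,12α-dihydroxy-20-oxogibberell-16-ene-7,19-dioic acid | C=C1C[C@]23C[C@H]1[C@@H](O)C[C@H]2[C@]1(C=O)CC[C@H](O)[C@@](C)(C(=O)O)[C@H]1[C@@H]3C(=O)O | target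

**Step count and risks**
Total steps: 10. Longest linear sequence: 10 (from 1; 2 and 6 enter as purchased reagents).

The three steps most likely to fail are steps 1, 2 and 4.

Step 1 (the proposed new method). The silyl enol ether may attack ortho, the phenoxenium ion may lose a propargylic proton to a quinone methide, and 4 may cyclise racemically in the acidic medium before it meets the chiral catalyst. The fallback uses known chemistry, sets out from 2 and comes back at 4. Knoevenagel condensation of 2 with 4-(tert-butyldimethylsilyloxy)cyclohexanone (TiCl4, pyridine, THF) gives dimethyl 2-[4-(tert-butyldimethylsilyloxy)cyclohexylidene]-3-oxopentanedioate F1. TiCl4-promoted conjugate propargylation with allenyltributylstannane (CH2Cl2, −78 °C) builds the quaternary carbon and gives dimethyl 2-[4-(tert-butyldimethylsilyloxy)-1-(prop-2-yn-1-yl)cyclohexyl]-3-oxopentanedioate F2. HF·pyridine gives dimethyl 2-[4-hydroxy-1-(prop-2-yn-1-yl)cyclohexyl]-3-oxopentanedioate F3, and Dess–Martin oxidation gives dimethyl 3-oxo-2-[4-oxo-1-(prop-2-yn-1-yl)cyclohexyl]pentanedioate F4. Double dehydrogenation of F4 with IBX (DMSO, 80 °C) gives 4.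

Step 2. Enantiocontrol may be eroded because 4 carries the labile C6 centre (the two enone arms are diastereotopic within each C6 epimer) and because uncatalysed cyclisation competes. The fallback sets out from 4 and comes back at 5, and replaces non-covalent base/H-bond activation by covalent iminium activation. The primary amine 9-amino(9-deoxy)epi-quinine or 9-amino(9-deoxy)epi-quinidine (20 mol%, its series chosen for the configuration of 5) with 2-fluorobenzoic acid (40 mol%) in toluene condenses reversibly with the dienone carbonyl; the chiral iminium ion lowers the LUMO of one enone arm, the pendant β-keto ester enol adds to it, and hydrolysis releases 5. This fallback makes no new isolable compound (F0).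

Step 4. Protonation at C5 may give the cis A/B junction, which cannot be corrected later. The fallback sets out from 9 and comes back at 14; it closes ring D first so that the classical Stork dissolving-metal reductive methylation can set C5 and C4 together.
- 9 is deprotonated at the vinylogous C6–H (NaH, 1.05 equiv) so that ring A is masked as its dienolate. KBH(sec-Bu)3 then reduces only the ring C enone, and TBSCl gives the 3,12-bis(tert-butyldimethylsilyloxy) 3,5(6),12-triene triester F5.
- The gold-catalysed cyclisation in CH2Cl2/MeOH closes ring D and returns ring A to the enone, giving the tetracyclic 12-oxo-16-ene alkylidene β-keto ester F6.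
- The same dienolate masking followed by KBH(sec-Bu)3 gives the 20,12α-lactone alkylidene β-keto ester F7.
- Li in NH3/THF (−78 °C), then MeI, gives the trans-fused 4β-methyl-4α-methoxycarbonyl 3-oxo 20,12α-lactone F8.
- KBH(sec-Bu)3 reduces C3 of F8 to the 3β-alcohol 14.

**Further compounds**
F1 | step 1 | dimethyl 2-[4-(tert-butyldimethylsilyloxy)cyclohexylidene]-3-oxopentanedioate | COC(=O)CC(=O)C(C(=O)OC)=C1CCC(O[Si](C)(C)C(C)(C)C)CC1
F2 | step 1 | dimethyl 2-[4-(tert-butyldimethylsilyloxy)-1-(prop-2-yn-1-yl)cyclohexyl]-3-oxopentanedioate | COC(=O)CC(=O)C(C(=O)OC)C1(CC#C)CCC(O[Si](C)(C)C(C)(C)C)CC1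
F3 | step 1 | dimethyl 2-[4-hydroxy-1-(prop-2-yn-1-yl)cyclohexyl]-3-oxopentanedioate | COC(=O)CC(=O)C(C(=O)OC)C1(CC#C)CCC(O)CC1
F4 | step 1 | dimethyl 3-oxo-2-[4-oxo-1-(prop-2-yn-1-yl)cyclohexyl]pentanedioate | COC(=O)CC(=O)C(C(=O)OC)C1(CC#C)CCC(=O)CC1
F0 | step 2 | none | none
F5 | step 4 | 3,12-bis(tert-butyldimethylsilyloxy) 3,5(6),12-triene triester with 8β-propargyl | C#CC[C@]23CC=C(O[Si](C)(C)C(C)(C)C)C[C@H]2[C@]1(C(=O)OC)CCC(O[Si](C)(C)C(C)(C)C)=C(C(=O)OC)C1=C3C(=O)OC
F6 | step 4 | tetracyclic 3,12-dioxo-4(5),16-diene triester (alkylidene β-keto ester) | C=C1C[C@]23C[C@H]1C(=O)C[C@H]2[C@]1(C(=O)OC)CCC(=O)C(C(=O)OC)=C1[C@@H]3C(=O)OC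
F7 | step 4 | 3-oxo-4(5),16-diene 7,19-dimethyl ester 20,12α-lactone | C=C1C[C@]23C[C@H]1[C@@H]4C[C@H]2[C@]1(C(=O)O4)CCC(=O)C(C(=O)OC)=C1[C@@H]3C(=O)OC
F8 | step 4 | dimethyl 3-oxogibberell-16-ene-7,19-dioate 20,12α-lactone | C=C1C[C@]23C[C@H]1[C@@H]4C[C@H]2[C@]1(C(=O)O4)CCC(=O)[C@@](C)(C(=O)OC)[C@H]1[C@@H]3C(=O)OC
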